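**Strategy.** The oxane ring is cut between C2, the carbon that carries both ring oxygen O1 and the trioxygenated aryl ring A, and the C3 methylene. C2 is thus an aryl aldehyde carbon in disguise, and C3–C4–C5 an allyl unit on the C6 carbinol. An acid-mediated Prins cyclization of an S-configured homoallylic alcohol (bearing the catechol arm) with protected 5-hydroxyvanillin joins both halves, forms C2–C3 and C4–O, closes the ring and sets C2 and C4 from C6 in one operation. The precursor is an acyclic E-oxocarbenium ion. Because the Prins reaction delivers the equatorial C4 oxygen, a Mitsunobu inversion then installs the axial C4 hydroxyl before global debenzylation.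

Key step: step 5

Remark on the chemistry: the oxane is numbered O1, C2 (bearing ring A, the 3,4-dihydroxy-5-methoxyphenyl group), C3, C4 (carbinol), C5 and C6 (bearing the two-carbon arm to ring B, the 3,4-dihydroxyphenyl group). The target is read as (2S,4S,6S): the two carbon substituents are cis and equatorial, and the C4 hydroxyl is axial, trans to both. All four phenols are carried as benzyl ethers.

Step 1
Reactants: 1 3,4-dihydroxy-5-methoxybenzaldehyde (5-hydroxyvanillin)
Product: 2 3,4-bis(benzyloxy)-5-methoxybenzaldehyde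
Conditions: BnBr (2.4 equiv), K2CO3 (3 equiv), DMF, 60 °C
Reagents that add atoms: benzyl bromide BrCc1ccccc1
Why: Williamson ether synthesis, in which both phenoxides are alkylated while the aldehyde is inert to carbonate base, should give ethers that survive every later step and leave in the final hydrogenolysis.

Step 2
Reactants: 3 3-(3,4-dihydroxyphenyl)propanoic acid (dihydrocaffeic acid)
Product: 4 benzyl 3-[3,4-bis(benzyloxy)phenyl]propanoate
Conditions: BnBr (3.5 equiv), K2CO3 (4 equiv), DMF, 60 °C, N2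
Reagents that add atoms: benzyl bromide BrCc1ccccc1
Why: Williamson etherification of both phenols with concurrent O-alkylation of the carboxylate should give the tribenzyl compound in one operation.

Step 3
Reactants: 4 benzyl 3-[3,4-bis(benzyloxy)phenyl]propanoate
Product: 5 3-[3,4-bis(benzyloxy)phenyl]propanal
Conditions: i-Bu2AlH (1.1 equiv), CH2Cl2, −78 °C; MeOH, aq. KNaC4H4O6
Reagents that add atoms: none
Why: Partial ester reduction should stop at the aldehyde, because the tetrahedral aluminium hemiacetal is stable at −78 °C and collapses only on work-up.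

Step 4
Reactants: 5 3-[3,4-bis(benzyloxy)phenyl]propanal
Product: 6 (3S)-1-[3,4-bis(benzyloxy)phenyl]hex-5-en-3-ol
Conditions: allylSnBu3 (1.5 equiv), (R)-BINOL (20 mol%), Ti(OiPr)4 (10 mol%), 4 Å MS, CH2Cl2, −20 °C; aq. NaHCO3
Reagents that add atoms: allyltributylstannane C=CC[Sn](CCCC)(CCCC)CCCC
Why: Keck asymmetric allylation, in which the (R)-BINOL–Ti(OiPr)4 Lewis acid should direct allyl transfer from tin to the Re face of the unbranched aldehyde, sets the carbinol centre as 3S.

Step 5
Reactants: 6 (3S)-1-[3,4-bis(benzyloxy)phenyl]hex-5-en-3-ol; 2 3,4-bis(benzyloxy)-5-methoxybenzaldehyde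
Product: 9 (2S,4R,6S)-2-[3,4-bis(benzyloxy)-5-methoxyphenyl]-6-{2-[3,4-bis(benzyloxy)phenyl]ethyl}oxan-4-ol, via E-oxocarbenium trifluoroacetate 7 (not isolated), via all-cis C4 trifluoroacetate 8 (not isolated)
Conditions: CF3CO2H (15 equiv), CH2Cl2, 0 °C to rt; concentrate; K2CO3, MeOH, rt
Reagents that add atoms: trifluoroacetic acid OC(=O)C(F)(F)F
Why: Prins cyclization, closest to the known CF3CO2H-mediated Prins reaction of secondary homoallylic alcohols with aryl aldehydes: 6 and 2 condense to the E-oxocarbenium ion 7, the terminal alkene carbon attacks the oxocarbenium carbon to form the C2–C3 bond, and the C4 cation is captured by trifluoroacetate to give 8, which K2CO3/MeOH cleaves to 9. The oxane ring closes in a 6-endo-trig mode through a chair transition state. C2 is controlled by the C6 centre, whose C–O bond is never broken: the arylethyl arm and the aryl group of the E-oxocarbenium both sit equatorial, so the 2,6-cis (2S,6S) ring should result. C4 is controlled by the same chair, since the delocalised oxan-4-yl cation is captured from the equatorial direction to give the all-cis 4R oxygen. The step needs ring closure to outrun 2-oxonia-Cope allyl transfer and Friedel–Crafts attack by the electron-rich ring B; conjugation of the oxocarbenium with ring A keeps 7 the favoured partner of the Cope pair, and ring B could only close a seven-membered ring.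

Step 6
Reactants: 9 (2S,4R,6S)-2-[3,4-bis(benzyloxy)-5-methoxyphenyl]-6-{2-[3,4-bis(benzyloxy)phenyl]ethyl}oxan-4-ol
Product: 10 (2S,4S,6S)-2-[3,4-bis(benzyloxy)-5-methoxyphenyl]-6-{2-[3,4-bis(benzyloxy)phenyl]ethyl}oxan-4-yl 4-nitrobenzoate
Conditions: 4-O2NC6H4CO2H (3 equiv), PPh3 (3 equiv), DIAD (3 equiv), THF, 0 °C to rt
Reagents that add atoms: 4-nitrobenzoic acid OC(=O)c1ccc(cc1)[N+](=O)[O-]
Why: Mitsunobu reaction, in which the equatorial C4 alcohol is activated as its alkoxyphosphonium ion and displaced by 4-nitrobenzoate with SN2 inversion, should turn 4R into the axial 4S ester.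

Step 7
Reactants: 10 (2S,4S,6S)-2-[3,4-bis(benzyloxy)-5-methoxyphenyl]-6-{2-[3,4-bis(benzyloxy)phenyl]ethyl}oxan-4-yl 4-nitrobenzoate
Product: 11 (2S,4S,6S)-2-[3,4-bis(benzyloxy)-5-methoxyphenyl]-6-{2-[3,4-bis(benzyloxy)phenyl]ethyl}oxan-4-ol
Conditions: K2CO3, MeOH/THF, rt
Reagents that add atoms: none
Why: Base-catalysed transesterification should cleave the electron-poor ester at its acyl carbon, so the C4–O bond and all three stereocentres stay untouched.

Step 8
Reactants: 11 (2S,4S,6S)-2-[3,4-bis(benzyloxy)-5-methoxyphenyl]-6-{2-[3,4-bis(benzyloxy)phenyl]ethyl}oxan-4-ol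
Product: 12 (2S,4S,6S)-2-(3,4-dihydroxy-5-methoxyphenyl)-6-[2-(3,4-dihydroxyphenyl)ethyl]oxan-4-ol (CNP0196753.1)
Conditions: H2 (1 atm), 10% Pd/C, EtOAc/MeOH, rt
Reagents that add atoms: none
Why: Catalytic hydrogenolysis should remove the four aryl benzyl ethers faster than it cleaves the benzylic C2–O1 bond of the ring, so the oxane and its stereocentres should survive and the methyl ether is untouched.

**Compound list**

1 | 3,4-dihydroxy-5-methoxybenzaldehyde (5-hydroxyvanillin) | COc1cc(C=O)cc(O)c1O | starting material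
2 | 3,4-bis(benzyloxy)-5-methoxybenzaldehyde | COc1cc(C=O)cc(OCc2ccccc2)c1OCc1ccccc1 | intermediate
3 | 3-(3,4-dihydroxyphenyl)propanoic acid (dihydrocaffeic acid) | OC(=O)CCc1ccc(O)c(O)c1 | starting material
4 | benzyl 3-[3,4-bis(benzyloxy)phenyl]propanoate | O=C(CCc1ccc(OCc2ccccc2)c(OCc2ccccc2)c1)OCc1ccccc1 | intermediate
5 | 3-[3,4-bis(benzyloxy)phenyl]propanal | O=CCCc1ccc(OCc2ccccc2)c(OCc2ccccc2)c1 | intermediate
6 | (3S)-1-[3,4-bis(benzyloxy)phenyl]hex-5-en-3-ol | C=CC[C@@H](O)CCc1ccc(OCc2ccccc2)c(OCc2ccccc2)c1 | intermediate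
7 | (E)-[3,4-bis(benzyloxy)-5-methoxybenzylidene][(3S)-1-[3,4-bis(benzyloxy)phenyl]hex-5-en-3-yl]oxonium trifluoroacetate (E-oxocarbenium ion) | C=CC[C@H](CCc1ccc(OCc2ccccc2)c(OCc2ccccc2)c1)/[O+]=C/c1cc(OC)c(OCc2ccccc2)c(OCc2ccccc2)c1.[O-]C(=O)C(F)(F)F | intermediate
8 | (2S,4R,6S)-2-[3,4-bis(benzyloxy)-5-methoxyphenyl]-6-{2-[3,4-bis(benzyloxy)phenyl]ethyl}oxan-4-yl trifluoroacetate | COc1cc([C@@H]2C[C@H](OC(=O)C(F)(F)F)C[C@H](CCc3ccc(OCc4ccccc4)c(OCc4ccccc4)c3)O2)cc(OCc2ccccc2)c1OCc1ccccc1 | intermediate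
9 | (2S,4R,6S)-2-[3,4-bis(benzyloxy)-5-methoxyphenyl]-6-{2-[3,4-bis(benzyloxy)phenyl]ethyl}oxan-4-ol (all-cis, equatorial hydroxyl) | COc1cc([C@@H]2C[C@H](O)C[C@H](CCc3ccc(OCc4ccccc4)c(OCc4ccccc4)c3)O2)cc(OCc2ccccc2)c1OCc1ccccc1 | intermediate
10 | (2S,4S,6S)-2-[3,4-bis(benzyloxy)-5-methoxyphenyl]-6-{2-[3,4-bis(benzyloxy)phenyl]ethyl}oxan-4-yl 4-nitrobenzoate | COc1cc([C@@H]2C[C@@H](OC(=O)c3ccc(cc3)[N+](=O)[O-])C[C@H](CCc3ccc(OCc4ccccc4)c(OCc4ccccc4)c3)O2)cc(OCc2ccccc2)c1OCc1ccccc1 | intermediate
11 | (2S,4S,6S)-2-[3,4-bis(benzyloxy)-5-methoxyphenyl]-6-{2-[3,4-bis(benzyloxy)phenyl]ethyl}oxan-4-ol (axial hydroxyl) | COc1cc([C@@H]2C[C@@H](O)C[C@H](CCc3ccc(OCc4ccccc4)c(OCc4ccccc4)c3)O2)cc(OCc2ccccc2)c1OCc1ccccc1 | intermediate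
12 | (2S,4S,6S)-2-(3,4-dihydroxy-5-methoxyphenyl)-6-[2-(3,4-dihydroxyphenyl)ethyl]oxan-4-ol (CNP0196753.1) | COc1cc([C@@H]2C[C@@H](O)C[C@H](CCc3ccc(O)c(O)c3)O2)cc(O)c1O | target

**Step count and risks**

Total step count: 8. Longest linear sequence: 7 steps (3 → 4 → 5 → 6 → 9 → 10 → 11 → 12).

Steps most likely to fail:

Step 5 (key step). The aryl-conjugated oxocarbenium ion is a weak electrophile, so ring closure may be slow. 2-Oxonia-Cope rearrangement followed by hydrolysis (allyl transfer between the two aldehydes) and ionisation of the electron-rich benzylic C–O bond could then compete. This would erode the enantiomeric purity and divert material into symmetrical oxanes. The fallback is a segment-coupling Prins cyclization, which generates the same cation without water or free aldehyde. It sets out from 2 and 6 and comes back to the route at 9. Pinnick oxidation of 2 (NaClO2, NaH2PO4, 2-methyl-2-butene, t-BuOH/H2O) should give 3,4-bis(benzyloxy)-5-methoxybenzoic acid F1. Steglich esterification with 6 (DCC, DMAP, CH2Cl2) should give (3S)-1-[3,4-bis(benzyloxy)phenyl]hex-5-en-3-yl 3,4-bis(benzyloxy)-5-methoxybenzoate F2. Reductive acetylation (i-Bu2AlH, CH2Cl2, −78 °C, then Ac2O, pyridine, DMAP) should give the α-acetoxy ether [3,4-bis(benzyloxy)-5-methoxyphenyl]{[(3S)-1-[3,4-bis(benzyloxy)phenyl]hex-5-en-3-yl]oxy}methyl acetate F3 as a mixture of acetal epimers, both of which ionise to the same cation. BF3·OEt2 and AcOH in hexane/CH2Cl2 at 0 °C should then close the ring to the all-cis (2S,4R,6S)-2-[3,4-bis(benzyloxy)-5-methoxyphenyl]-6-{2-[3,4-bis(benzyloxy)phenyl]ethyl}oxan-4-yl acetate F4. K2CO3 in MeOH returns 9.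

Step 8. Hydrogenolysis of the benzylic C2–O1 bond (ring opening at the carbon activated by ring A) may compete with O-debenzylation, or the catechol products may poison the catalyst so that debenzylation stalls. The fallback is a non-reductive Lewis-acid debenzylation. It sets out from 11 and arrives directly at 12 with no new intermediate: BCl3 with pentamethylbenzene as benzyl-cation scavenger, CH2Cl2, −78 °C, then MeOH quench. At this temperature the aryl methyl ether should stay intact.

Step 6. The alkoxyphosphonium intermediate may undergo elimination to a dihydropyran instead of substitution, or activation of the ring alcohol may be incomplete. The fallback is a redox inversion. It sets out from 9 and comes back at 11, so step 7 is then not needed. Dess–Martin periodinane (NaHCO3, CH2Cl2) should give (2S,6S)-2-[3,4-bis(benzyloxy)-5-methoxyphenyl]-6-{2-[3,4-bis(benzyloxy)phenyl]ethyl}oxan-4-one F5. Li[(s-Bu)3BH] (L-Selectride) in THF at −78 °C should deliver hydride from the less hindered equatorial face and give the axial alcohol 11.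

**Further compounds**

F1 | step 5 | 3,4-bis(benzyloxy)-5-methoxybenzoic acid | COc1cc(C(=O)O)cc(OCc2ccccc2)c1OCc1ccccc1
F2 | step 5 | (3S)-1-[3,4-bis(benzyloxy)phenyl]hex-5-en-3-yl 3,4-bis(benzyloxy)-5-methoxybenzoate | C=CC[C@H](CCc1ccc(OCc2ccccc2)c(OCc2ccccc2)c1)OC(=O)c1cc(OC)c(OCc2ccccc2)c(OCc2ccccc2)c1
F3 | step 5 | [3,4-bis(benzyloxy)-5-methoxyphenyl]{[(3S)-1-[3,4-bis(benzyloxy)phenyl]hex-5-en-3-yl]oxy}methyl acetate (acetal epimers) | C=CC[C@H](CCc1ccc(OCc2ccccc2)c(OCc2ccccc2)c1)OC(OC(C)=O)c1cc(OC)c(OCc2ccccc2)c(OCc2ccccc2)c1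
F4 | step 5 | (2S,4R,6S)-2-[3,4-bis(benzyloxy)-5-methoxyphenyl]-6-{2-[3,4-bis(benzyloxy)phenyl]ethyl}oxan-4-yl acetate | COc1cc([C@@H]2C[C@H](OC(C)=O)C[C@H](CCc3ccc(OCc4ccccc4)c(OCc4ccccc4)c3)O2)cc(OCc2ccccc2)c1OCc1ccccc1
F5 | step 6 | (2S,6S)-2-[3,4-bis(benzyloxy)-5-methoxyphenyl]-6-{2-[3,4-bis(benzyloxy)phenyl]ethyl}oxan-4-one | COc1cc([C@@H]2CC(=O)C[C@H](CCc3ccc(OCc4ccccc4)c(OCc4ccccc4)c3)O2)cc(OCc2ccccc2)c1OCc1ccccc1
F0 | step 8 | none | none
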